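**Plan**

1. Target 14 is 7-hydroxy-5-methoxy-3-(4-methoxybenzyl)-6-methyl-4-oxo-4H-chromene-8-carbaldehyde. The retrosynthesis cuts, in order: C8–CHO, the O7–benzyl bond, C2–C3 of the pyranone, the three aryl O–C bonds (O-methyl, O–CH2SPh, O-benzyl), and the C4–C4a aryl ketone bond.
2. Enabling feature: in the 4-pyranone ring C2 is a lone CH between O1 (the oxygen on C8a) and C3, the α-carbon of the C4 ketone. A one-carbon unit already bound to the C8a oxygen and raised to the formate oxidation level can therefore reach C3 through the six-membered array O1–C8a–C4a–C4–C3 and become C2, as the oxidised O-methyl does in homoisoflavonoid biogenesis.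
3. The unit is carried as a (phenylsulfinyl)methyl ether. Halogenating agents split O,S-acetals ArOCH2SR into ArOCH2Cl and a sulfenyl halide, whereas the sulfoxide gives the aryloxy thionium ion by a normal Pummerer reaction, and the phenyl group leaves O–CH2 as the only α-position.
4. Forward order: Friedel–Crafts acylation of methylphloroglucinol, 4'-O-benzylation, 6'-O-phenylthiomethylation at the less hindered ortho hydroxyl, 2'-O-methylation, S-oxidation, Pummerer ring closure to the chromone (the only ring formed), hydrogenolysis, C8 formylation.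
5. Stereochemistry: the target has no stereocentre, so the single enantiomer asked for is the one achiral compound and nothing has to be set; sulfoxide 8 is used as the racemate.

Key step: step 6

**Route**

Step 1
Reactants: 1 2,4,6-trihydroxytoluene; 2 3-(4-methoxyphenyl)propanoic acid
Product: 3 3-(4-methoxyphenyl)-1-(2,4,6-trihydroxy-3-methylphenyl)propan-1-one
Conditions: BF3·OEt2 (neat), 85 °C; then aq. NaOAc
Reagents that add atoms: none
Why: Friedel–Crafts acylation of a phloroglucinol by a free carboxylic acid in BF3 etherate is standard for acylphloroglucinols, the two open ring positions of 1 are equivalent so only one ketone can form, and the acyl group deactivates the ring against a second acylation.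

Step 2
Reactants: 3 3-(4-methoxyphenyl)-1-(2,4,6-trihydroxy-3-methylphenyl)propan-1-one
Product: 4 1-[4-(benzyloxy)-2,6-dihydroxy-3-methylphenyl]-3-(4-methoxyphenyl)propan-1-one
Conditions: BnBr (1.05 equiv), K2CO3 (1.1 equiv), DMF, 0 °C → rt
Reagents that add atoms: benzyl bromide, BrCc1ccccc1
Why: Williamson etherification under carbonate control, in which the 4'-hydroxyl, para to the ketone and not hydrogen-bonded, is the most acidic phenol of a 2,4,6-trihydroxyaryl ketone and is benzylated first when one equivalent of halide is used.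

Step 3
Reactants: 4 1-[4-(benzyloxy)-2,6-dihydroxy-3-methylphenyl]-3-(4-methoxyphenyl)propan-1-one; 5 chloromethyl phenyl sulfide
Product: 6 1-[4-(benzyloxy)-2-hydroxy-3-methyl-6-[(phenylsulfanyl)methoxy]phenyl]-3-(4-methoxyphenyl)propan-1-one
Conditions: K2CO3, NaI (cat.), DMF, 45 °C
Reagents that add atoms: none
Why: Williamson etherification with an α-chloro sulfide (phenylthiomethyl ether formation), in which the 6'-hydroxyl has only H-5' as neighbour whereas the 2'-hydroxyl is wedged between the acyl group and the 3'-methyl, so the first alkylation should go to O-6' and the remaining chelated hydroxyl should resist a second one.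

Step 4
Reactants: 6 1-[4-(benzyloxy)-2-hydroxy-3-methyl-6-[(phenylsulfanyl)methoxy]phenyl]-3-(4-methoxyphenyl)propan-1-one
Product: 7 1-[4-(benzyloxy)-2-methoxy-3-methyl-6-[(phenylsulfanyl)methoxy]phenyl]-3-(4-methoxyphenyl)propan-1-one
Conditions: MeI, K2CO3, DMF, 45 °C
Reagents that add atoms: iodomethane, CI
Why: Williamson O-methylation of the chelated, hindered phenol under carbonate conditions, while the α-aryloxy phenyl sulfide is too poor a nucleophile to be S-methylated by iodomethane without a silver salt.

Step 5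
Reactants: 7 1-[4-(benzyloxy)-2-methoxy-3-methyl-6-[(phenylsulfanyl)methoxy]phenyl]-3-(4-methoxyphenyl)propan-1-one
Product: 8 1-[4-(benzyloxy)-2-methoxy-3-methyl-6-[(phenylsulfinyl)methoxy]phenyl]-3-(4-methoxyphenyl)propan-1-one (racemic at sulfur)
Conditions: mCPBA (1.0 equiv), CH2Cl2, −78 → −30 °C
Reagents that add atoms: 3-chloroperoxybenzoic acid, OOC(=O)c1cccc(Cl)c1
Why: Chemoselective sulfide-to-sulfoxide oxidation by one equivalent of peracid at low temperature, where sulfur reacts far faster than the ketone (Baeyer–Villiger) or the arenes and the sulfone is not reached.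

Step 6
Reactants: 8 1-[4-(benzyloxy)-2-methoxy-3-methyl-6-[(phenylsulfinyl)methoxy]phenyl]-3-(4-methoxyphenyl)propan-1-one
Product: 11 7-(benzyloxy)-5-methoxy-3-(4-methoxybenzyl)-6-methyl-4H-chromen-4-one, via enol silane thionium triflate 9 (not isolated), via 2-(phenylsulfanyl)chroman-4-one 10 (not isolated)
Conditions: TMSOTf (4 equiv), i-Pr2NEt (5 equiv), CH2Cl2 (0.01 M), −78 → 0 °C; then DBU, rt; aq. NaOH wash
Reagents that add atoms: none
Why: Proposed new method: TMSOTf silylates the sulfoxide oxygen, the amine removes the acidic proton of the O–CH2–S carbon and loss of silanolate leaves the aryloxy(phenylsulfanyl)methylium (thionium) ion, while the same reagent pair converts the ketone into its enol silane, as in 9. The enol carbon C3 adds to the cationic carbon (the future C2) in a Mukaiyama-type alkylation to give 10, and base then expels thiophenol across C2–C3, so the sulfur delivers the chromone oxidation level without a dehydrogenation. The closest known reactions are silicon-induced Pummerer reactions intercepted by enol silanes and the Lewis-acid alkylation of enol silanes by α-chloro sulfides; an aryloxymethyl sulfoxide has not been used as the thionium source in such a ring closure. The pyranone closes in a 6-(enolendo)-exo-trig mode, and C2 and C3 of 10 form without control and both become sp2 in 11, so no stereocentre has to be set. The step needs a normal Pummerer course instead of fragmentation to an aryloxymethyl cation, and C-alkylation at C3 instead of O- or aryl alkylation. The phenyl group leaves O–CH2 as the only α-position and no sulfenyl halide can form, the silylated enol oxygen cannot compete and any O,O,S-orthoester from carbonyl participation can re-ionise, and the tether offers the anisole ring only a nine-membered or larger ring.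

Step 7
Reactants: 11 7-(benzyloxy)-5-methoxy-3-(4-methoxybenzyl)-6-methyl-4H-chromen-4-one
Product: 12 7-hydroxy-5-methoxy-3-(4-methoxybenzyl)-6-methyl-4H-chromen-4-one
Conditions: H2 (1 atm), 10% Pd/C, EtOAc, rt, stopped at one equivalent of H2
Reagents that add atoms: none
Why: Catalytic hydrogenolysis of a benzyl aryl ether, which should be faster than reduction of the C2=C3 bond of a 3-substituted chromone (a vinylogous ester), and the sulfur left the molecule in step 6 and is washed out, so the catalyst should not be poisoned.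

Step 8
Reactants: 12 7-hydroxy-5-methoxy-3-(4-methoxybenzyl)-6-methyl-4H-chromen-4-one
Product: 14 7-hydroxy-5-methoxy-3-(4-methoxybenzyl)-6-methyl-4-oxo-4H-chromene-8-carbaldehyde, via 8-iminomethyl aldimine 13 (not isolated)
Conditions: hexamethylenetetramine, AcOH, 100 °C; then 3 M aq. HCl, 80 °C
Reagents that add atoms: hexamethylenetetramine, C1N2CN3CN1CN(C2)C3; water, O
Why: Duff ortho-formylation of a phenol, in which C8 is the only free ring position ortho to the 7-hydroxyl (C6 carries the methyl), is further activated by the para 5-methoxy group and the ortho ring oxygen, and the anisole ring, lacking a free hydroxyl, should not react in acetic acid.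

**Compound list**

1 | 2,4,6-trihydroxytoluene (2-methylbenzene-1,3,5-triol) | Cc1c(O)cc(O)cc1O | starting material
2 | 3-(4-methoxyphenyl)propanoic acid | COc1ccc(CCC(=O)O)cc1 | starting material
3 | 3-(4-methoxyphenyl)-1-(2,4,6-trihydroxy-3-methylphenyl)propan-1-one | COc1ccc(CCC(=O)c2c(O)cc(O)c(C)c2O)cc1 | intermediate
4 | 1-[4-(benzyloxy)-2,6-dihydroxy-3-methylphenyl]-3-(4-methoxyphenyl)propan-1-one | COc1ccc(CCC(=O)c2c(O)cc(OCc3ccccc3)c(C)c2O)cc1 | intermediate
5 | chloromethyl phenyl sulfide | ClCSc1ccccc1 | starting material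
6 | 1-[4-(benzyloxy)-2-hydroxy-3-methyl-6-[(phenylsulfanyl)methoxy]phenyl]-3-(4-methoxyphenyl)propan-1-one | COc1ccc(CCC(=O)c2c(OCSc3ccccc3)cc(OCc4ccccc4)c(C)c2O)cc1 | intermediate
7 | 1-[4-(benzyloxy)-2-methoxy-3-methyl-6-[(phenylsulfanyl)methoxy]phenyl]-3-(4-methoxyphenyl)propan-1-one | COc1ccc(CCC(=O)c2c(OCSc3ccccc3)cc(OCc4ccccc4)c(C)c2OC)cc1 | intermediate
8 | 1-[4-(benzyloxy)-2-methoxy-3-methyl-6-[(phenylsulfinyl)methoxy]phenyl]-3-(4-methoxyphenyl)propan-1-one, racemic at sulfur | COc1ccc(CCC(=O)c2c(OCS(=O)c3ccccc3)cc(OCc4ccccc4)c(C)c2OC)cc1 | intermediate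
9 | [5-(benzyloxy)-3-methoxy-4-methyl-2-[(1Z)-3-(4-methoxyphenyl)-1-(trimethylsilyloxy)prop-1-en-1-yl]phenoxy]methylidene(phenyl)sulfonium triflate (thionium ion of 8 with the ketone as its Z enol silane) | COc1ccc(C/C=C(\O[Si](C)(C)C)c2c(OC=[S+]c3ccccc3)cc(OCc4ccccc4)c(C)c2OC)cc1.[O-]S(=O)(=O)C(F)(F)F | intermediate
10 | 7-(benzyloxy)-5-methoxy-3-(4-methoxybenzyl)-6-methyl-2-(phenylsulfanyl)chroman-4-one, racemic mixture of C2/C3 diastereomers | COc1ccc(CC2C(Sc3ccccc3)Oc3cc(OCc4ccccc4)c(C)c(OC)c3C2=O)cc1 | intermediate
11 | 7-(benzyloxy)-5-methoxy-3-(4-methoxybenzyl)-6-methyl-4H-chromen-4-one | COc1ccc(Cc2coc3cc(OCc4ccccc4)c(C)c(OC)c3c2=O)cc1 | intermediate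
12 | 7-hydroxy-5-methoxy-3-(4-methoxybenzyl)-6-methyl-4H-chromen-4-one | COc1ccc(Cc2coc3cc(O)c(C)c(OC)c3c2=O)cc1 | intermediate
13 | 7-hydroxy-8-(iminomethyl)-5-methoxy-3-(4-methoxybenzyl)-6-methyl-4H-chromen-4-one (Duff aldimine, drawn in its simplest N–H form) | COc1ccc(Cc2coc3c(C=N)c(O)c(C)c(OC)c3c2=O)cc1 | intermediate
14 | 7-hydroxy-5-methoxy-3-(4-methoxybenzyl)-6-methyl-4-oxo-4H-chromene-8-carbaldehyde | COc1ccc(Cc2coc3c(C=O)c(O)c(C)c(OC)c3c2=O)cc1 | target

**Step count**

Total: 8 steps. Longest linear sequence: 8 steps (1 → 14); 2 and 5 enter as commercial materials.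

**Steps most likely to fail**

Step 6. The thionium ion may be intercepted before the C–C bond forms. Capture by triflate or silanolate followed by hydrolysis would return the phenol, the ketone oxygen could trap the cation, or intermolecular arylation could take over at higher concentration. The fallback sets out from 7 and uses the classical order of bond formation. Mercury(II)-assisted hydrolysis of the O,S-acetal (HgCl2, CaCO3, MeCN–H2O) should free 1-[4-(benzyloxy)-6-hydroxy-2-methoxy-3-methylphenyl]-3-(4-methoxyphenyl)propan-1-one F1. Heating F1 with N,N-dimethylformamide dimethyl acetal in toluene at 110 °C should give (E)-1-[4-(benzyloxy)-6-hydroxy-2-methoxy-3-methylphenyl]-3-(dimethylamino)-2-(4-methoxybenzyl)prop-2-en-1-one F2, which cyclises in the same flask with loss of dimethylamine. The fallback returns to the route at 11.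

Step 3. Steric discrimination between the two ortho hydroxyls may be insufficient, so that alkylation also occurs at O-2' or at both oxygens. The fallback sets out from 3 and replaces selective alkylation by chelation-controlled dealkylation.
- Exhaustive benzylation (BnBr in excess, K2CO3, DMF, 70 °C) should give 3-(4-methoxyphenyl)-1-[2,4,6-tris(benzyloxy)-3-methylphenyl]propan-1-one F3.
- One equivalent of BCl3 (CH2Cl2, −78 °C) should cleave the ortho benzyl ether that is compressed between the carbonyl and the methyl group, giving 1-[4,6-bis(benzyloxy)-2-hydroxy-3-methylphenyl]-3-(4-methoxyphenyl)propan-1-one F4.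
- Methylation (MeI, K2CO3, DMF) leads to 1-[4,6-bis(benzyloxy)-2-methoxy-3-methylphenyl]-3-(4-methoxyphenyl)propan-1-one F5.
- MgBr2·OEt2 (toluene–Et2O, 80 °C) should remove only the benzyl group ortho to the carbonyl and give 1-[4-(benzyloxy)-6-hydroxy-2-methoxy-3-methylphenyl]-3-(4-methoxyphenyl)propan-1-one F6, the same substance as F1.
- Alkylation of F6 with 5 (K2CO3, NaI, DMF) returns to the route at 7.

Step 8. Electrophilic substitution at C8 may be sluggish, because the 7-hydroxyl is conjugated with the C4 carbonyl, and prolonged heating may lead to resinification. The fallback sets out from 12 and brings in the carbon by a sigmatropic shift that does not depend on the nucleophilicity of C8.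
- Allylation (allyl bromide, K2CO3, acetone) should give 7-(allyloxy)-5-methoxy-3-(4-methoxybenzyl)-6-methyl-4H-chromen-4-one F7.
- Claisen rearrangement (N,N-diethylaniline, 190 °C) can only deliver the allyl group to C8 and should give 8-allyl-7-hydroxy-5-methoxy-3-(4-methoxybenzyl)-6-methyl-4H-chromen-4-one F8.
- Alkene isomerisation (PdCl2(MeCN)2 cat., toluene, 80 °C) should give 7-hydroxy-5-methoxy-3-(4-methoxybenzyl)-6-methyl-8-[(E)-prop-1-en-1-yl]-4H-chromen-4-one F9.
- Lemieux–Johnson cleavage (OsO4 cat., NaIO4, 2,6-lutidine, dioxane–H2O) returns to the route at 14.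

**Further compounds**

F1 | step 6 | 1-[4-(benzyloxy)-6-hydroxy-2-methoxy-3-methylphenyl]-3-(4-methoxyphenyl)propan-1-one | COc1ccc(CCC(=O)c2c(O)cc(OCc3ccccc3)c(C)c2OC)cc1
F2 | step 6 | (E)-1-[4-(benzyloxy)-6-hydroxy-2-methoxy-3-methylphenyl]-3-(dimethylamino)-2-(4-methoxybenzyl)prop-2-en-1-one | COc1ccc(C/C(=C\N(C)C)C(=O)c2c(O)cc(OCc3ccccc3)c(C)c2OC)cc1
F3 | step 3 | 3-(4-methoxyphenyl)-1-[2,4,6-tris(benzyloxy)-3-methylphenyl]propan-1-one | COc1ccc(CCC(=O)c2c(OCc3ccccc3)cc(OCc4ccccc4)c(C)c2OCc5ccccc5)cc1
F4 | step 3 | 1-[4,6-bis(benzyloxy)-2-hydroxy-3-methylphenyl]-3-(4-methoxyphenyl)propan-1-one | COc1ccc(CCC(=O)c2c(OCc3ccccc3)cc(OCc4ccccc4)c(C)c2O)cc1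
F5 | step 3 | 1-[4,6-bis(benzyloxy)-2-methoxy-3-methylphenyl]-3-(4-methoxyphenyl)propan-1-one | COc1ccc(CCC(=O)c2c(OCc3ccccc3)cc(OCc4ccccc4)c(C)c2OC)cc1
F6 | step 3 | 1-[4-(benzyloxy)-6-hydroxy-2-methoxy-3-methylphenyl]-3-(4-methoxyphenyl)propan-1-one (same substance as F1) | COc1ccc(CCC(=O)c2c(O)cc(OCc3ccccc3)c(C)c2OC)cc1
F7 | step 8 | 7-(allyloxy)-5-methoxy-3-(4-methoxybenzyl)-6-methyl-4H-chromen-4-one | COc1ccc(Cc2coc3cc(OCC=C)c(C)c(OC)c3c2=O)cc1
F8 | step 8 | 8-allyl-7-hydroxy-5-methoxy-3-(4-methoxybenzyl)-6-methyl-4H-chromen-4-one | COc1ccc(Cc2coc3c(CC=C)c(O)c(C)c(OC)c3c2=O)cc1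
F9 | step 8 | 7-hydroxy-5-methoxy-3-(4-methoxybenzyl)-6-methyl-8-[(E)-prop-1-en-1-yl]-4H-chromen-4-one | COc1ccc(Cc2coc3c(/C=C/C)c(O)c(C)c(OC)c3c2=O)cc1
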